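**Retrosynthetic overview**
1. Last bond C11=C12: E-selective Horner–Wadsworth–Emmons union of an acetylenic C15 hydroxy aldehyde with a C25 polyenyl phosphonate, so the 9E enyne never passes through an ylide or an allyl cation.
2. C25 phosphonate: symmetry-breaking mono-olefination of a symmetric C10 triene bisphosphonate with the C15 aldehyde made from (R)-α-ionone.
3. Key step: the symmetric C10 triene comes from furan, which is opened oxidatively to (Z)-but-2-enedial and olefinated twice in the same flask (the furan carbons become C14–C15=C15'–C14').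
4. Acetylenic half: Sonogashira coupling of the enol triflate of (4R,6R)-actinol with (E)-3-methylpent-2-en-4-yn-1-ol, then allylic oxidation.
5. Rings: no ring is built. Both six-membered rings arrive intact with their stereocentres (ε ring from (R)-α-ionone, hydroxy ring from actinol); the only ring event is the opening of furan.

Assumption: (R)-α-ionone (≥98% ee), (4R,6R)-4-hydroxy-2,2,6-trimethylcyclohexan-1-one (actinol) and (E)-3-methylpent-2-en-4-yn-1-ol are bought as such.

**Route**

Step 1
Reactants: 1 furan (1.2 equiv); 2 ethyl 2-(triphenylphosphoranylidene)propanoate (2.2 equiv)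
Product: 5 diethyl (2E,4E,6E)-2,7-dimethylocta-2,4,6-trienedioate, via (Z)-but-2-enedial 3 (not isolated), via 4Z-triene diester 4 (not isolated)
Conditions: dimethyldioxirane (0.08 M in acetone, 1.0 equiv), −78 → 0 °C; then 2, CH2Cl2, 0 °C → rt; then I2 (5 mol %), rt, daylight
Reagents that add atoms: none
Why: Dimethyldioxirane epoxidises furan and the epoxide opens to the cis-enedial (oxidative dearomatisation), both formyl groups undergo E-selective Wittig olefination with the stabilised ylide (both dial oxygens leave on phosphorus), and iodine catalysis equilibrates the central Z bond to the all-E triene.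

Step 2
Reactants: 5 diethyl (2E,4E,6E)-2,7-dimethylocta-2,4,6-trienedioate
Product: 6 (2E,4E,6E)-2,7-dimethylocta-2,4,6-triene-1,8-diol
Conditions: i-Bu2AlH (4.5 equiv), CH2Cl2, −78 → 0 °C; aq. KNaC4H4O6
Reagents that add atoms: none
Why: 1,2-Reduction of the conjugated diester with i-Bu2AlH gives the bis-allylic diol without touching the triene geometry.

Step 3
Reactants: 6 (2E,4E,6E)-2,7-dimethylocta-2,4,6-triene-1,8-diol
Product: 8 tetraethyl [(2E,4E,6E)-2,7-dimethylocta-2,4,6-triene-1,8-diyl]bis(phosphonate), via C10 dibromide 7 (not isolated)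
Conditions: PBr3 (0.75 equiv), Et2O, −10 °C, dark; then P(OEt)3 (neat, excess), 100 °C
Reagents that add atoms: triethyl phosphite, CCOP(OCC)OCC
Why: SN2 bromination of both allylic alcohols followed by Michaelis–Arbuzov reaction installs the two phosphonates with retention of the E,E,E triene.

Step 4
Reactants: 9 (R)-α-ionone; 10 diethyl (cyanomethyl)phosphonate (1.25 equiv)
Product: 11 (2E,4E)-3-methyl-5-[(1R)-2,6,6-trimethylcyclohex-2-en-1-yl]penta-2,4-dienenitrile
Conditions: NaH (1.2 equiv), THF, 0 °C → rt; chromatography to remove the 2Z isomer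
Reagents that add atoms: none
Why: Horner–Wadsworth–Emmons olefination of the methyl ketone gives mainly the 2E nitrile (about 3:1), and the weakly basic phosphonate anion leaves the doubly allylic ring stereocentre untouched.

Step 5
Reactants: 11 (2E,4E)-3-methyl-5-[(1R)-2,6,6-trimethylcyclohex-2-en-1-yl]penta-2,4-dienenitrile
Product: 13 (2E,4E)-3-methyl-5-[(1R)-2,6,6-trimethylcyclohex-2-en-1-yl]penta-2,4-dienal, via aldimine 12 (not isolated)
Conditions: i-Bu2AlH (1.2 equiv), hexane/toluene, −78 °C; then wet SiO2, 0 °C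
Reagents that add atoms: water, O
Why: Partial reduction of the nitrile to the N-aluminio aldimine and hydrolysis on work-up (nitrile-to-aldehyde reduction) gives the enal with the ring stereocentre and both double bonds unchanged.

Step 6
Reactants: 8 tetraethyl [(2E,4E,6E)-2,7-dimethylocta-2,4,6-triene-1,8-diyl]bis(phosphonate) (3 equiv); 13 (2E,4E)-3-methyl-5-[(1R)-2,6,6-trimethylcyclohex-2-en-1-yl]penta-2,4-dienal (1 equiv)
Product: 14 diethyl {(2E,4E,6E,8E,10E,12E)-2,7,11-trimethyl-13-[(1R)-2,6,6-trimethylcyclohex-2-en-1-yl]trideca-2,4,6,8,10,12-hexaen-1-yl}phosphonate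
Conditions: NaN(SiMe3)2 (1.0 equiv), THF/DMPU, −78 °C; then 13, −78 → −20 °C; excess 8 recovered
Reagents that add atoms: none
Why: Symmetry-breaking mono Horner–Wadsworth–Emmons reaction, in which one equivalent of base makes only the monoanion of the symmetric bisphosphonate (used in threefold excess), so one terminus olefinates and the new disubstituted double bond is formed E.

Step 7
Reactants: 15 (4R,6R)-4-hydroxy-2,2,6-trimethylcyclohexan-1-one (actinol)
Product: 18 (4R)-4-hydroxy-2,6,6-trimethylcyclohex-1-en-1-yl trifluoromethanesulfonate, via silyl ether 16 (not isolated), via silyl enol triflate 17 (not isolated)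
Conditions: (Me3Si)2NH (0.6 equiv), Me3SiCl (cat.), CH2Cl2, rt, evaporate; LiN(i-Pr)2 (1.2 equiv), THF, −78 → 0 °C, then PhNTf2, 0 °C → rt; 1 M HCl, THF, 0 °C
Reagents that add atoms: N-phenylbis(trifluoromethanesulfonimide), O=S(=O)(N(c1ccccc1)S(=O)(=O)C(F)(F)F)C(F)(F)F
Why: Transient O-silylation masks the alcohol, the only enolisable position (the C-6 methine) is deprotonated and the enolate O-triflated (enol triflate formation), which erases the C-6 stereocentre while the carbinol centre stays (R), and dilute acid removes the silyl group.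

Step 8
Reactants: 18 (4R)-4-hydroxy-2,6,6-trimethylcyclohex-1-en-1-yl trifluoromethanesulfonate; 19 (E)-3-methylpent-2-en-4-yn-1-ol (1.3 equiv)
Product: 20 (2E)-5-[(4R)-4-hydroxy-2,6,6-trimethylcyclohex-1-en-1-yl]-3-methylpent-2-en-4-yn-1-ol
Conditions: Pd(PPh3)4 (5 mol %), CuI (10 mol %), Et3N, DMF, 25–45 °C, Ar, dark
Reagents that add atoms: none
Why: Sonogashira coupling (zerovalent palladium with CuI) of the tetrasubstituted enol triflate with the terminal alkyne forms the C6–C7 bond and carries the E geometry of the enynol unchanged into the product.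

Step 9
Reactants: 20 (2E)-5-[(4R)-4-hydroxy-2,6,6-trimethylcyclohex-1-en-1-yl]-3-methylpent-2-en-4-yn-1-ol
Product: 21 (2E)-5-[(4R)-4-hydroxy-2,6,6-trimethylcyclohex-1-en-1-yl]-3-methylpent-2-en-4-ynal
Conditions: MnO2 (20 equiv), CH2Cl2, 0 °C, dark; filter, use at once
Reagents that add atoms: none
Why: MnO2 oxidises only the primary allylic alcohol (chemoselective allylic oxidation) and leaves the homoallylic secondary carbinol and the E enyne intact.

Step 10
Reactants: 14 diethyl {(2E,4E,6E,8E,10E,12E)-2,7,11-trimethyl-13-[(1R)-2,6,6-trimethylcyclohex-2-en-1-yl]trideca-2,4,6,8,10,12-hexaen-1-yl}phosphonate (1.1 equiv); 21 (2E)-5-[(4R)-4-hydroxy-2,6,6-trimethylcyclohex-1-en-1-yl]-3-methylpent-2-en-4-ynal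
Product: 22 crocoxanthin, (all-E)-(3R,6'R)-7,8-didehydro-β,ε-caroten-3-ol (CNP0322200.1)
Conditions: NaN(SiMe3)2 (1.1 equiv), THF/DMPU, −78 °C; then 21, −78 → −20 °C, dark; aq. NH4Cl; crystallisation in the cold
Reagents that add atoms: none
Why: E-selective Horner–Wadsworth–Emmons olefination forms C11=C12 under cold, non-acidic conditions, so the kinetically fixed 9E enyne and both stereocentres are preserved, and the free hydroxyl (less acidic than the phosphonate) needs no protection.

**Compound list**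
1 | furan | c1ccoc1 | starting material
2 | ethyl 2-(triphenylphosphoranylidene)propanoate | CCOC(=O)C(C)=P(c1ccccc1)(c1ccccc1)c1ccccc1 | starting material
3 | (Z)-but-2-enedial | O=C/C=C\C=O | intermediate
4 | diethyl (2E,4Z,6E)-2,7-dimethylocta-2,4,6-trienedioate | CCOC(=O)/C(C)=C/C=C\C=C(/C)C(=O)OCC | intermediate
5 | diethyl (2E,4E,6E)-2,7-dimethylocta-2,4,6-trienedioate | CCOC(=O)/C(C)=C/C=C/C=C(\C)C(=O)OCC | intermediate
6 | (2E,4E,6E)-2,7-dimethylocta-2,4,6-triene-1,8-diol | OC/C(C)=C/C=C/C=C(\C)CO | intermediate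
7 | (2E,4E,6E)-1,8-dibromo-2,7-dimethylocta-2,4,6-triene | BrC/C(C)=C/C=C/C=C(\C)CBr | intermediate
8 | tetraethyl [(2E,4E,6E)-2,7-dimethylocta-2,4,6-triene-1,8-diyl]bis(phosphonate) | CCOP(=O)(OCC)C/C(C)=C/C=C/C=C(\C)CP(=O)(OCC)OCC | intermediate
9 | (R)-α-ionone, (3E)-4-[(1R)-2,6,6-trimethylcyclohex-2-en-1-yl]but-3-en-2-one | CC1=CCCC(C)(C)[C@H]1/C=C/C(C)=O | starting material
10 | diethyl (cyanomethyl)phosphonate | CCOP(=O)(CC#N)OCC | starting material
11 | (2E,4E)-3-methyl-5-[(1R)-2,6,6-trimethylcyclohex-2-en-1-yl]penta-2,4-dienenitrile | CC1=CCCC(C)(C)[C@H]1/C=C/C(C)=C/C#N | intermediate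
12 | (2E,4E)-3-methyl-5-[(1R)-2,6,6-trimethylcyclohex-2-en-1-yl]penta-2,4-dien-1-imine | CC1=CCCC(C)(C)[C@H]1/C=C/C(C)=C/C=N | intermediate
13 | (2E,4E)-3-methyl-5-[(1R)-2,6,6-trimethylcyclohex-2-en-1-yl]penta-2,4-dienal | CC1=CCCC(C)(C)[C@H]1/C=C/C(C)=C/C=O | intermediate
14 | diethyl {(2E,4E,6E,8E,10E,12E)-2,7,11-trimethyl-13-[(1R)-2,6,6-trimethylcyclohex-2-en-1-yl]trideca-2,4,6,8,10,12-hexaen-1-yl}phosphonate | CC1=CCCC(C)(C)[C@H]1/C=C/C(C)=C/C=C/C(C)=C/C=C/C=C(\C)CP(=O)(OCC)OCC | intermediate
15 | (4R,6R)-4-hydroxy-2,2,6-trimethylcyclohexan-1-one (actinol) | O=C1[C@H](C)C[C@@H](O)CC1(C)C | starting material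
16 | (4R,6R)-2,2,6-trimethyl-4-[(trimethylsilyl)oxy]cyclohexan-1-one | O=C1[C@H](C)C[C@@H](O[Si](C)(C)C)CC1(C)C | intermediate
17 | (4R)-2,6,6-trimethyl-4-[(trimethylsilyl)oxy]cyclohex-1-en-1-yl trifluoromethanesulfonate | FC(F)(F)S(=O)(=O)OC1=C(C)C[C@@H](O[Si](C)(C)C)CC1(C)C | intermediate
18 | (4R)-4-hydroxy-2,6,6-trimethylcyclohex-1-en-1-yl trifluoromethanesulfonate | FC(F)(F)S(=O)(=O)OC1=C(C)C[C@@H](O)CC1(C)C | intermediate
19 | (E)-3-methylpent-2-en-4-yn-1-ol | OC/C=C(\C)C#C | starting material
20 | (2E)-5-[(4R)-4-hydroxy-2,6,6-trimethylcyclohex-1-en-1-yl]-3-methylpent-2-en-4-yn-1-ol | OC/C=C(\C)C#CC1=C(C)C[C@@H](O)CC1(C)C | intermediate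
21 | (2E)-5-[(4R)-4-hydroxy-2,6,6-trimethylcyclohex-1-en-1-yl]-3-methylpent-2-en-4-ynal | O=C/C=C(\C)C#CC1=C(C)C[C@@H](O)CC1(C)C | intermediate
22 | crocoxanthin, (all-E)-(3R,6'R)-7,8-didehydro-β,ε-caroten-3-ol | CC1=CCCC(C)(C)[C@H]1/C=C/C(C)=C/C=C/C(C)=C/C=C/C=C(C)/C=C/C=C(\C)C#CC1=C(C)C[C@@H](O)CC1(C)C | target

**Step count**
Total steps: 10. Longest linear sequence: 5 (steps 1, 2, 3, 6, 10 from furan); the α-ionone branch (4, 5, 6, 10) and the actinol branch (7, 8, 9, 10) are 4 steps each.

**Three steps most likely to fail, with fallbacks**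

Step 1 (one-flask ring opening and double olefination). The cis-enedial can polymerise, or residual dioxirane can oxidise the ylide. The fallback sets out from 1 and returns at 5. Furan is treated with Br2 in MeOH over Na2CO3 at −40 °C to give 2,5-dimethoxy-2,5-dihydrofuran F1. F1 is hydrolysed and isomerised with Amberlyst-15 in water/acetone to isolable (E)-but-2-enedial F2. F2 is then olefinated with 2 (2.1 equiv, CH2Cl2, rt), which gives 5 directly as the all-E isomer without the iodine step.

Step 7 (transient silylation and triflation of a hindered ketone). Enolisation of the hindered methine may be incomplete, or the silyl ether may not survive. The fallback sets out from 15 and returns at 20, with no oxygen protection at all. Actinol is condensed with N2H4·H2O (Et3N, EtOH, reflux) to (4R,6R)-4-hydroxy-2,2,6-trimethylcyclohexan-1-one hydrazone F3. F3 is oxidised with I2 and 1,1,3,3-tetramethylguanidine (THF/Et2O, 0 °C, Barton vinyl iodide synthesis) to (1R)-4-iodo-3,5,5-trimethylcyclohex-3-en-1-ol F4. F4 is coupled with 19 under the conditions of step 8 to give 20.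

Step 10 (final olefination with the labile enynal 21). Aldehyde 21 may isomerise at C9 or decompose under base. The fallback sets out from 14 and returns at 22, and moves the sp2–sp bond formation to the end. Alcohol 19 is oxidised with MnO2 (CH2Cl2, 0 °C) to (2E)-3-methylpent-2-en-4-ynal F5. F5 is condensed with the anion of 14 (NaN(SiMe3)2, THF/DMPU, −78 °C) to (all-E)-3,7,12,16-tetramethyl-18-[(1R)-2,6,6-trimethylcyclohex-2-en-1-yl]octadeca-3,5,7,9,11,13,15,17-octaen-1-yne F6. F6 is joined to triflate 18 by Sonogashira coupling (Pd(PPh3)4, CuI, Et3N, DMF, 40 °C, dark) to give 22.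

**Further compounds**
F1 | step 1 | 2,5-dimethoxy-2,5-dihydrofuran | COC1C=CC(OC)O1
F2 | step 1 | (E)-but-2-enedial | O=C/C=C/C=O
F3 | step 7 | (4R,6R)-4-hydroxy-2,2,6-trimethylcyclohexan-1-one hydrazone | NN=C1[C@H](C)C[C@@H](O)CC1(C)C
F4 | step 7 | (1R)-4-iodo-3,5,5-trimethylcyclohex-3-en-1-ol | IC1=C(C)C[C@@H](O)CC1(C)C
F5 | step 10 | (2E)-3-methylpent-2-en-4-ynal | O=C/C=C(\C)C#C
F6 | step 10 | (all-E)-3,7,12,16-tetramethyl-18-[(1R)-2,6,6-trimethylcyclohex-2-en-1-yl]octadeca-3,5,7,9,11,13,15,17-octaen-1-yne | CC1=CCCC(C)(C)[C@H]1/C=C/C(C)=C/C=C/C(C)=C/C=C/C=C(C)/C=C/C=C(\C)C#C
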